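**Retrosynthetic overview**
Ring atoms: C1 (CMe2), C2 (CHBr), C3 (CH2), C4 (CHCl), C5 (=C7H–C8H2Br), C6 (CHCl). The plan rests on the triad C6–C1(CH3)2–C2(H)Br. A secondary neopentylic bromide beside the quaternary carbon, with heteroatom-bearing C6 on the other side, is the retron O=C6–C1Me2–C2HBr of a bromonium-triggered 1,2-methyl shift.
Target 28 ⇒ (C8 Cl/Br exchange, C6 OH→Cl with inversion, C8–O cleavage) bicyclic 2,5-dihydrofuran 21, whose C6–O–C8 bridge locks the C5=C7 geometry ⇒ (1,4-chloroetherification: C4–Cl and O–C8) dienol 19.
19 ⇒ (Stille C5–C7, Luche reduction, α-iodination) bromocyclohexenone 14 ⇒ (metathesis C4=C5, α-methylenation of the acetyl group) open-chain bromoketone 7.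
7 ⇒ (asymmetric bromination with methyl shift: C2–Br and second C1–CH3) achiral dienol 5 ⇒ (methylalumination/allylation) 2-methylbut-3-yn-2-ol, AlMe3 and allyl bromide.
Ring order: carbocycle (ring A) in step 5; temporary dihydrofuran (ring B) closed in step 9 and reopened in step 10.

Key step: step 2

Assumption: the ring face carrying the C2 bromine is called β and the other α; of the pseudoenantiomeric (DHQD)2PHAL and (DHQ)2PHAL, the catalyst that delivers bromine to the alkene face that leads to (S)-7 is the one used.

**Step 1**
Reactants: 1 2-methylbut-3-yn-2-ol; 2 trimethylaluminium; 3 allyl bromide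
Product: 5 (E)-2,3-dimethylhepta-3,6-dien-2-ol, via alkenylalane 4 (not isolated)
Conditions: AlMe3 (3 equiv), Cp2ZrCl2 (0.25 equiv), CH2Cl2, 0 °C to rt; then allyl bromide, Pd(PPh3)4 (5 mol %), THF, rt; aq. Rochelle salt
Reagents that add atoms: trimethylaluminium 2, C[Al](C)C; allyl bromide 3, C=CCBr
Why: Negishi zirconium-catalysed methylalumination adds CH3 and Al syn across the terminal alkyne (CH3 to the internal carbon, the hydroxyl being masked in situ as its aluminium alkoxide), and the palladium-catalysed allylation of the alkenylalane keeps the geometry, so the allyl group ends trans to the carbinol carbon as required for the E alkene.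

**Step 2**
Reactants: 5 (E)-2,3-dimethylhepta-3,6-dien-2-ol; 6 N-bromosuccinimide
Product: 7 (S)-4-bromo-3,3-dimethylhept-6-en-2-one
Conditions: NBS (1.1 equiv), (DHQD)2PHAL or (DHQ)2PHAL (10 mol %, the pseudoenantiomer chosen for (S)-7), PhCO2H (20 mol %), toluene/CHCl3 1:1, −40 °C, dark
Reagents that add atoms: N-bromosuccinimide 6, O=C1CCC(=O)N1Br
Why: Proposed new method: catalyst-bound NBS transfers Br+ to the trisubstituted alkene of 5, the bromonium ion loosens at its tertiary carbon (future C1), and the carbinol methyl group lying anti to that C–Br bond shifts from the carbinol carbon (future C6) while the hydroxyl proton passes to the succinimide anion, so that the C2–Br bond, the second C1–CH3 bond and the C6 ketone arise in one event. The closest known reaction type is the cinchona-alkaloid-catalysed halogenation/semipinacol rearrangement of tertiary allylic alcohols, which is established for ring expansions of strained carbinols and for aryl shifts but not for a methyl shift in an open chain; the cation involved is that of the pinacol rearrangement, for which methyl migration is the normal course, and both groups on the carbinol carbon are methyl, so no other group can migrate. No ring is closed. The single new stereocentre C2 (S) is decided only by the alkene face that receives bromine, which is controlled by the chiral pocket of the catalyst through hydrogen bonding to the tertiary hydroxyl; C1 becomes CMe2 and carries no stereochemical information. Chemoselectivity for the trisubstituted over the terminal alkene follows from its higher nucleophilicity and from the hydroxyl anchor, and the regiochemistry (Br on the CH carbon) from Markovnikov opening toward the tertiary centre. Epoxide closure and proton loss from the vinylic methyl are the exits to be suppressed, for which the carboxylic acid additive (reversible epoxide closure) and the low temperature are chosen.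

**Step 3**
Reactants: 7 (S)-4-bromo-3,3-dimethylhept-6-en-2-one; 8 N,N-dimethylmethyleneiminium iodide (Eschenmoser's salt)
Product: 10 (S)-5-bromo-1-(dimethylamino)-4,4-dimethyloct-7-en-3-one, via lithium enolate 9 (not isolated)
Conditions: LiHMDS (1.05 equiv), THF, −78 °C; then CH2=NMe2+ I−, −78 to 0 °C
Reagents that add atoms: Eschenmoser's salt 8, C[N+](C)=C.[I-]; lithium hexamethyldisilazide, [Li]N([Si](C)(C)C)[Si](C)(C)C (supplies only the lithium of 9)
Why: Mannich reaction of a preformed lithium enolate with an iminium salt: C1 is quaternary, so only the acetyl CH3 (future C5) can be deprotonated, and at −78 °C the hindered neopentylic bromide neither eliminates nor alkylates the enolate, so C2 is untouched.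

**Step 4**
Reactants: 10 (S)-5-bromo-1-(dimethylamino)-4,4-dimethyloct-7-en-3-one; 11 iodomethane
Product: 13 (S)-5-bromo-4,4-dimethylocta-1,7-dien-3-one, via methiodide 12 (not isolated)
Conditions: MeI, Et2O, rt; then sat. aq. NaHCO3/CH2Cl2, rt
Reagents that add atoms: iodomethane 11, CI (its CH3 and iodide are carried by 12 only and leave again)
Why: Exhaustive methylation followed by E1cB (Hofmann-type) loss of trimethylamine from the β-ammonio ketone needs only bicarbonate, a base too weak to eliminate HBr toward C3.

**Step 5**
Reactants: 13 (S)-5-bromo-4,4-dimethylocta-1,7-dien-3-one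
Product: 14 (S)-5-bromo-6,6-dimethylcyclohex-2-en-1-one
Conditions: second-generation Hoveyda–Grubbs catalyst (3 mol %), CH2Cl2 (0.01 M), 40 °C
Reagents that add atoms: none
Why: Ring-closing metathesis of an enone–alkene pair, a standard entry to cyclohex-2-enones: the catalyst loads on the terminal alkene, closes the six-membered ring A at C4=C5 onto the vinyl ketone with loss of ethene, and its neutral conditions leave the C2 bromide and its configuration alone.

**Step 6**
Reactants: 14 (S)-5-bromo-6,6-dimethylcyclohex-2-en-1-one; 15 iodine
Product: 16 (S)-5-bromo-2-iodo-6,6-dimethylcyclohex-2-en-1-one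
Conditions: I2, pyridine/CH2Cl2 1:1, 0 °C to rt
Reagents that add atoms: iodine 15, [I][I]
Why: α-Iodination of an enone by the Baylis–Hillman-type addition–elimination sequence (pyridine adds at C4, the enolate is iodinated at C5, pyridine leaves), pyridine being too weak a base for the γ-deprotonation at C3 that would expel bromide.

**Step 7**
Reactants: 16 (S)-5-bromo-2-iodo-6,6-dimethylcyclohex-2-en-1-one
Product: 17 (1S,5S)-5-bromo-2-iodo-6,6-dimethylcyclohex-2-en-1-ol (OH β, cis to Br)
Conditions: NaBH4, CeCl3·7H2O, MeOH, −78 to −20 °C
Reagents that add atoms: none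
Why: Luche 1,2-reduction: hydride reaches C6 from the α face because the β face is screened by the pseudoaxial C1 methyl in the bromine-equatorial conformer and by the bromine itself in the bromine-axial one, which sets the C6 hydroxyl β (cis to Br), while the cold protic medium protonates the alkoxide before it can fragment against the C2–Br bond.

**Step 8**
Reactants: 17 (1S,5S)-5-bromo-2-iodo-6,6-dimethylcyclohex-2-en-1-ol; 18 tributyl(vinyl)stannane
Product: 19 (1R,5S)-5-bromo-2-ethenyl-6,6-dimethylcyclohex-2-en-1-ol
Conditions: Bu3SnCH=CH2, Pd2(dba)3 (2.5 mol %), AsPh3 (10 mol %), NMP, rt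
Reagents that add atoms: tributyl(vinyl)stannane 18, C=C[Sn](CCCC)(CCCC)CCCC
Why: Stille coupling of an alkenyl iodide: zerovalent palladium inserts into the C5–I bond far faster than into the hindered secondary C2–Br bond, the base-free medium forms no alkoxide that could fragment, and coupling after the reduction avoids the dimerisation-prone 2-vinylcyclohexenone.

**Step 9**
Reactants: 19 (1R,5S)-5-bromo-2-ethenyl-6,6-dimethylcyclohex-2-en-1-ol; 20 N-chlorosuccinimide
Product: 21 (4S,6S,7aR)-6-bromo-4-chloro-7,7-dimethyl-2,4,5,6,7,7a-hexahydro-1-benzofuran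
Conditions: NCS (1.05 equiv), (CF3)2CHOH/CH2Cl2 1:4, −20 °C, dark
Reagents that add atoms: N-chlorosuccinimide 20, O=C1CCC(=O)N1Cl
Why: Proposed new method: Cl+ from NCS (activated by hydrogen bonding to the fluorinated alcohol) attacks the more nucleophilic trisubstituted ring alkene at C4 along the axial trajectory of the bromine-equatorial half-chair, that is on the α face away from the pseudoaxial C1 methyl and the C6 oxygen, the charge spreads over C5–C7–C8 of the s-trans diene, and the β-hydroxyl on C6, held cis to C8 in that conformer, closes ring B at the primary terminus C8 (formally 5-endo, the closure by which (Z)-4-hydroxyallyl cations give 2,5-dihydrofurans), so that C4–Cl is set trans to the oxygen and the C5=C7 geometry is fixed by the ring; the closest known reaction types are the 1,4-halocyclisations of conjugated dienes and enynes and the 5-endo haloetherification of homoallylic alcohols.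

**Step 10**
Reactants: 21 (4S,6S,7aR)-6-bromo-4-chloro-7,7-dimethyl-2,4,5,6,7,7a-hexahydro-1-benzofuran; 22 boron trichloride
Product: 24 (1R,2E,3S,5S)-5-bromo-3-chloro-2-(2-chloroethylidene)-6,6-dimethylcyclohexan-1-ol (CH2Cl arm cis to C6), via dichloroboryl ether 23 (not isolated)
Conditions: BCl3 (1 M in CH2Cl2, 1.1 equiv), CH2Cl2, −78 °C; then ice-water
Reagents that add atoms: boron trichloride 22, ClB(Cl)Cl
Why: Lewis-acid ether cleavage: BCl3 binds the ring oxygen and chloride opens the oxonium ion by SN2 at the unhindered primary allylic C8 rather than at neopentylic C6, so the C6–O bond, its configuration and the alkene geometry are kept, and chloride rather than bromide is placed on C8 here so that the following chlorination cannot scramble two different halides.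

**Step 11**
Reactants: 24 (1R,2E,3S,5S)-5-bromo-3-chloro-2-(2-chloroethylidene)-6,6-dimethylcyclohexan-1-ol; 25 hexachloroacetone
Product: 26 (2S,3Z,4S,6S)-6-bromo-2,4-dichloro-3-(2-chloroethylidene)-1,1-dimethylcyclohexane
Conditions: PPh3, Cl3CC(O)CCl3, CH2Cl2, −20 °C to rt
Reagents that add atoms: hexachloroacetone 25, ClC(Cl)(Cl)C(=O)C(Cl)(Cl)Cl
Why: Appel-type deoxychlorination (PPh3/hexachloroacetone, the variant known to turn secondary allylic alcohols into unrearranged chlorides with inversion): C6 has no β-hydrogen so elimination is excluded, allylic overlap loosens the C–O bond enough to offset the neopentylic hindrance, and chloride enters from the α face opposite the leaving group and the pseudoaxial C1 methyl, giving the axial α-chloride, the only C6 epimer free of A(1,3) strain with the cis CH2Cl arm.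

**Step 12**
Reactants: 26 (2S,3Z,4S,6S)-6-bromo-2,4-dichloro-3-(2-chloroethylidene)-1,1-dimethylcyclohexane; 27 lithium bromide
Product: 28 (2S,3Z,4S,6S)-6-bromo-3-(2-bromoethylidene)-2,4-dichloro-1,1-dimethylcyclohexane (target)
Conditions: LiBr (10 equiv), acetone, rt
Reagents that add atoms: lithium bromide 27, [Li+].[Br-]
Why: Finkelstein halide exchange: SN2 at the primary allylic C8–Cl bond is much faster than at the two flanked secondary allylic chlorides or at the neopentylic C2 bromide, and the poorly soluble LiCl pulls the equilibrium, so only C8 is exchanged and neither a stereocentre nor the alkene geometry is touched.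

**Compound list**
1 | 2-methylbut-3-yn-2-ol | CC(C)(O)C#C | starting material
2 | trimethylaluminium | C[Al](C)C | starting material
3 | allyl bromide | C=CCBr | starting material
4 | alkenylalane: dimethylaluminium (E)-4-(dimethylalumanyl)-2,3-dimethylbut-3-en-2-olate | C[Al](C)OC(C)(C)/C(C)=C/[Al](C)C | intermediate (not isolated)
5 | (E)-2,3-dimethylhepta-3,6-dien-2-ol | CC(C)(O)/C(C)=C/CC=C | intermediate
6 | N-bromosuccinimide | O=C1CCC(=O)N1Br | starting material
7 | (S)-4-bromo-3,3-dimethylhept-6-en-2-one | CC(=O)C(C)(C)[C@@H](Br)CC=C | intermediate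
8 | N,N-dimethylmethyleneiminium iodide (Eschenmoser's salt) | C[N+](C)=C.[I-] | starting material
9 | lithium enolate: lithium (S)-4-bromo-3,3-dimethylhepta-1,6-dien-2-olate | [Li]OC(=C)C(C)(C)[C@@H](Br)CC=C | intermediate (not isolated)
10 | (S)-5-bromo-1-(dimethylamino)-4,4-dimethyloct-7-en-3-one | CN(C)CCC(=O)C(C)(C)[C@@H](Br)CC=C | intermediate
11 | iodomethane | CI | starting material
12 | methiodide: (S)-5-bromo-N,N,N,4,4-pentamethyl-3-oxooct-7-en-1-aminium iodide | C[N+](C)(C)CCC(=O)C(C)(C)[C@@H](Br)CC=C.[I-] | intermediate (not isolated)
13 | (S)-5-bromo-4,4-dimethylocta-1,7-dien-3-one | C=CC(=O)C(C)(C)[C@@H](Br)CC=C | intermediate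
14 | (S)-5-bromo-6,6-dimethylcyclohex-2-en-1-one | CC1(C)[C@@H](Br)CC=CC1=O | intermediate
15 | iodine | [I][I] | starting material
16 | (S)-5-bromo-2-iodo-6,6-dimethylcyclohex-2-en-1-one | CC1(C)[C@@H](Br)CC=C(I)C1=O | intermediate
17 | (1S,5S)-5-bromo-2-iodo-6,6-dimethylcyclohex-2-en-1-ol | CC1(C)[C@@H](Br)CC=C(I)[C@H]1O | intermediate
18 | tributyl(vinyl)stannane | C=C[Sn](CCCC)(CCCC)CCCC | starting material
19 | (1R,5S)-5-bromo-2-ethenyl-6,6-dimethylcyclohex-2-en-1-ol | CC1(C)[C@@H](Br)CC=C(C=C)[C@H]1O | intermediate
20 | N-chlorosuccinimide | O=C1CCC(=O)N1Cl | starting material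
21 | (4S,6S,7aR)-6-bromo-4-chloro-7,7-dimethyl-2,4,5,6,7,7a-hexahydro-1-benzofuran | CC1(C)[C@@H](Br)C[C@H](Cl)C2=CCO[C@@H]12 | intermediate
22 | boron trichloride | ClB(Cl)Cl | starting material
23 | dichloroboryl ether of 24 | CC1(C)[C@@H](Br)C[C@H](Cl)/C(=C/CCl)[C@H]1OB(Cl)Cl | intermediate (not isolated)
24 | (1R,2E,3S,5S)-5-bromo-3-chloro-2-(2-chloroethylidene)-6,6-dimethylcyclohexan-1-ol | CC1(C)[C@@H](Br)C[C@H](Cl)/C(=C/CCl)[C@H]1O | intermediate
25 | hexachloroacetone | ClC(Cl)(Cl)C(=O)C(Cl)(Cl)Cl | starting material
26 | (2S,3Z,4S,6S)-6-bromo-2,4-dichloro-3-(2-chloroethylidene)-1,1-dimethylcyclohexane | CC1(C)[C@@H](Br)C[C@H](Cl)/C(=C/CCl)[C@@H]1Cl | intermediate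
27 | lithium bromide | [Li+].[Br-] | starting material
28 | (2S,3Z,4S,6S)-6-bromo-3-(2-bromoethylidene)-2,4-dichloro-1,1-dimethylcyclohexane | CC1(C)[C@@H](Br)C[C@H](Cl)/C(=C/CBr)[C@@H]1Cl | target

**Step count**
Total step count: 12.
Longest linear sequence: 12 steps (1 to 28).

**Steps most likely to fail**

Step 2. The methyl shift may lose out to closure of the hydroxyl onto the bromonium carbon or to proton loss from the vinylic methyl, and the catalyst may discriminate the two alkene faces poorly.
- The fallback sets out from 5 and comes back at 7, and lets oxygen instead of bromine trigger the shift.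
- Shi epoxidation (D-fructose-derived ketone, Oxone, buffered MeCN/dimethoxymethane/water, 0 °C) should oxidise only the trisubstituted alkene. It should give 2-[(2S,3R)-2-methyl-3-(prop-2-enyl)oxiran-2-yl]propan-2-ol F1.
- BF3·OEt2 in CH2Cl2 at −78 °C then induces the known semipinacol rearrangement of a tertiary 2,3-epoxy alcohol, with the methyl shifting anti to the opening C–O bond. The product is (R)-4-hydroxy-3,3-dimethylhept-6-en-2-one F2, whose carbinol centre keeps the epoxide configuration.
- Appel bromination (CBr4, PPh3, CH2Cl2) replaces the hydroxyl with inversion and should deliver 7.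

Step 9. The chloronium ion may be captured at C5 or by an outside nucleophile, Cl+ may attack the vinyl terminus, or the 5-endo closure may be too slow. The fallback sets out from 19 and comes back at 24, using only known reaction types.
- Hydroxyl-directed epoxidation (VO(acac)2, tBuOOH, CH2Cl2, 0 °C) should put the oxygen on the β face of C4=C5 and give the epoxy alcohol F3.
- Acetylation (Ac2O, pyridine) gives the epoxy acetate F4, in which a hydride shift from C6 is no longer favoured.
- TiCl4 in CH2Cl2 at −78 °C opens the vinyl epoxide in the SN2' sense. This is the reaction by which 2-alkyl-2-vinyloxiranes give 4-chlorobut-2-en-1-ols with the CH2Cl group trans to the carbinol carbon. Here that places C8 trans to C4 and cis to C6, in the chlorohydrin acetate F5.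
- PPh3/hexachloroacetone converts the unhindered allylic 4β-hydroxyl into the 4α-chloride with inversion, giving the dichloro acetate F6.
- iBu2AlH in CH2Cl2 at −78 °C removes the acetate without forming a free alkoxide, which gives 24.

Step 11. Backside attack at neopentylic C6 may be so slow that allylic transposition of chloride to C7 or a methyl shift takes over. The fallback sets out from 24 and comes back at 26, and replaces concerted displacement by ionisation and face-selective capture.
- MsCl and 2,6-lutidine in CH2Cl2 at −40 °C give the mesylate F7.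
- F7 is left to ionise in CH2Cl2/(CF3)2CHOH in the presence of Bu4NCl.
- The allyl cation carries more charge on C6 than on C7, which sits next to the CH2Cl group.
- Chloride should be taken up on the α face, anti to the pseudoaxial C1 methyl, because only the axial chloride escapes A(1,3) strain with the cis CH2Cl arm.
- The much poorer leaving group at C4 stays bound under these conditions.

**Further compounds**
F1 | step 2 | 2-[(2S,3R)-2-methyl-3-(prop-2-enyl)oxiran-2-yl]propan-2-ol | CC(C)(O)[C@@]1(C)O[C@@H]1CC=C
F2 | step 2 | (R)-4-hydroxy-3,3-dimethylhept-6-en-2-one | CC(=O)C(C)(C)[C@H](O)CC=C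
F3 | step 9 | epoxy alcohol: 4-bromo-3,3-dimethyl-1-vinyl-7-oxabicyclo[4.1.0]heptan-2-ol (OH, epoxide O and Br all β) | CC1(C)[C@@H](Br)C[C@H]2O[C@@]2(C=C)[C@H]1O
F4 | step 9 | epoxy acetate: acetate of F3 | CC1(C)[C@@H](Br)C[C@H]2O[C@@]2(C=C)[C@H]1OC(C)=O
F5 | step 9 | chlorohydrin acetate: 5-bromo-2-(2-chloroethylidene)-3-hydroxy-6,6-dimethylcyclohexyl acetate (OAc, OH and Br β; CH2Cl cis to C6) | CC1(C)[C@@H](Br)C[C@@H](O)/C(=C/CCl)[C@H]1OC(C)=O
F6 | step 9 | dichloro acetate: acetate of 24 | CC1(C)[C@@H](Br)C[C@H](Cl)/C(=C/CCl)[C@H]1OC(C)=O
F7 | step 11 | mesylate: methanesulfonate of 24 | CC1(C)[C@@H](Br)C[C@H](Cl)/C(=C/CCl)[C@H]1OS(C)(=O)=O
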